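In the early minutes of this flask, reagent has to come over from the second phase and is taken up once there, and the choice of the next run depends on how much each of these matters.

    reagent in the reaction phase ⇌ reagent in the second phase, rate k1*([reagent in the reaction phase] - [reagent in the second phase]/K1) per volume of the first phase (K1 = 0.367, k1 = 0.285 /min)
    starting material + reagent in the reaction phase → target (k2 = 0.701 /M/min)
    reagent in the reaction phase + target ⇌ idle adduct, settled at all times (K3 = 230 /M)
    2 reagent in the reaction phase → homo dimer (k4 = 0.229 /M/min)
    target ⇌ isomer of the product (K5 = 1.36, k5 = 0.0613 /min)

starting material 0.20 M; reagent in the second phase 1.00 equiv; time 8.0 min; volume of the second phase over the first 1.0

- what is said of target includes idle adduct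
- for a step with 2 of a species take k times the square, and two of it per event
- in the second phase: reagent in the second phase; everything else is in the first
- charges count per volume of the first phase; a concentration in a rate is the amount of a species over the volume of its own phase; every rate counts per litre of the first phase
- run time (flask): 8.0 min

- amount of target and idle adduct together at 8.0 min, in percent of the starting material charged
- the change that raises the amount of target and idle adduct together at 8.0 min, in percent of the starting material charged most ("none" if none brings more than 2 percentage points) (dawn / summer / none)
- amount of target and idle adduct together at 8.0 min, in percent of the starting material charged, after dawn

**Early lag.** An even split between the phases is the zero of the scale, and the partition here puts 73.2% of the reagent in the reaction phase at balance, which is 0.146 M if none were used. By transfer alone the phases approach balance with a half-time of 0.653 min, far shorter than the run of 8.0 min. Dawn, the doubling of the transfer coefficient, halves that half-time, and at the mean pace of our reckoning below, the time saved is worth about 1.2 percentage points, under the 2 points below which a change counts as useless.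

**Reagent cost.** The equation for the making of target says one reagent per target, and that is our second zero. But target also binds reagent, so we define the reagent cost as the reagent removed per target made: one for the making, plus the bound share, which is the binding constant times the reagent in the reaction phase, over one plus that product. At the balance level this cost is 1.97.

**Next run.** Counting cost and homo dimer, the reagent pool of both phases shrinks, at the balance level with the full charge of starting material, at a fractional pace of 0.251 /min. We hold that pace steady, ignore the lag, and let starting material fall in pseudo-first-order fashion against the reagent present, which gives 29.8%. The same reckoning with the reagent in the second phase doubled (summer) and the cost held gives 46.3%, a gain far above that of dawn, so we would charge more reagent. The forecast gave 31%, 33% after dawn and summer as the best change, holding that “transfer is only a short early lag”.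

**What stood.** The simulation gives 31.0% for the flask, 32.1% after dawn, and summer as the best change, worth 21 points against 1.2 points for dawn. In the flask at 8.00 min, with 0.0434 M of reagent in the reaction phase, the cost is 1.91, and the making of target uses that reagent 4.8 times as fast as the loss to homo dimer. In the neighbour charged with 0.80 M of starting material, 0.0349 M of reagent in the reaction phase at 8.00 min gives a cost of 1.89, and its target, idle adduct counted, stands at 45.0% of the starting material charged, with idle adduct at 40.1% of that same charge.

All constants are those of an exercise; the rest is arithmetic.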